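The cyclohexene is numbered C1 (OAc), C2 (OH), C3 (OH), C4=C5 (C5 bears C7H2OBz), C6 (OBz). Everything rests on closing the six-membered ring at C1–C2: both atoms are carbinol carbons of a cis-glycol that lies trans to the oxygens on C3 and C6, so they are joined as two aldehyde carbons of like polarity by a reductive SmI2 pinacol cyclisation. The precursor is an acyclic (Z)-hex-3-enedial carrying the C6 and C7 benzoates and a silyl ether on O3; its C3 and C6 stereocentres are set by anti additions to the two enantiomers of glyceraldehyde acetonide. One operation forms the carbocycle and both new stereocentres; the acetate is then placed on the axial O1.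

Key step: step 8

Remark: both enantiomers of glyceraldehyde acetonide are taken as commercial (used freshly distilled); acyclic intermediates keep the atom numbers C1–C7 defined above, and the dioxolane rings serve only as masked formyl groups.

Step 1
Reactants: 1 tert-butyldimethyl(prop-2-yn-1-yloxy)silane; 2 (S)-2,2-dimethyl-1,3-dioxolane-4-carbaldehyde
Product: 5 (1R)-4-[(tert-butyldimethylsilyl)oxy]-1-[(4S)-2,2-dimethyl-1,3-dioxolan-4-yl]but-2-yn-1-ol, via lithium acetylide 3 (not isolated), via alkynylzinc bromide 4 (not isolated)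
Conditions: n-BuLi, THF, −78 °C; ZnBr2, −78 → 0 °C; then 2, −78 °C → rt
Reagents that add atoms: none
Why: Carbonyl alkynylation under Felkin–Anh (non-chelation) control, in which the alkynylzinc reagent should enter anti to the dioxolane C–O bond and give mainly the anti adduct with the (R)-carbinol at C3, the dioxolane being a masked C2 aldehyde.

Step 2
Reactants: 5 (1R)-4-[(tert-butyldimethylsilyl)oxy]-1-[(4S)-2,2-dimethyl-1,3-dioxolan-4-yl]but-2-yn-1-ol
Product: 7 (1R,2Z)-4-[(tert-butyldimethylsilyl)oxy]-1-[(4S)-2,2-dimethyl-1,3-dioxolan-4-yl]-3-iodobut-2-en-1-ol, via cyclic alkenylaluminate 6 (not isolated)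
Conditions: NaAlH2(OCH2CH2OMe)2, THF, 0 °C → rt; EtOAc quench; then I2, THF, −78 → 0 °C
Reagents that add atoms: iodine, II
Why: Hydroxyl-directed trans-hydroalumination of the propargylic alcohol (hydride to C4, aluminium to C5 in a five-membered alkoxyaluminate) followed by iodinolysis with retention should give the (Z)-iodoalkene, which fixes the later cis relationship of C3 and C6 across C4=C5.

Step 3
Reactants: 7 (1R,2Z)-4-[(tert-butyldimethylsilyl)oxy]-1-[(4S)-2,2-dimethyl-1,3-dioxolan-4-yl]-3-iodobut-2-en-1-ol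
Product: 8 (4S)-4-[(1R,2Z)-1,4-bis[(tert-butyldimethylsilyl)oxy]-3-iodobut-2-en-1-yl]-2,2-dimethyl-1,3-dioxolane
Conditions: TBSOTf, 2,6-lutidine, CH2Cl2, −78 → 0 °C
Reagents that add atoms: tert-butyldimethylsilyl triflate, CC(C)(C)[Si](C)(C)OS(=O)(=O)C(F)(F)F
Why: Silyl triflate silylation of the hindered secondary allylic alcohol masks O3, so that it is neither benzoylated in step 6 nor part of a cleavable 1,2-diol in step 7.

Step 4
Reactants: 8 (4S)-4-[(1R,2Z)-1,4-bis[(tert-butyldimethylsilyl)oxy]-3-iodobut-2-en-1-yl]-2,2-dimethyl-1,3-dioxolane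
Product: 9 (2Z,4R)-4-[(tert-butyldimethylsilyl)oxy]-4-[(4S)-2,2-dimethyl-1,3-dioxolan-4-yl]-2-iodobut-2-en-1-ol
Conditions: HF·pyridine, pyridine, THF, 0 °C
Reagents that add atoms: none
Why: Selective fluoride desilylation, in which the unhindered primary allylic silyl ether on C7 should be cleaved much faster than the secondary one on C3 under pyridine-buffered HF, with the acetonide untouched.

Step 5
Reactants: 9 (2Z,4R)-4-[(tert-butyldimethylsilyl)oxy]-4-[(4S)-2,2-dimethyl-1,3-dioxolan-4-yl]-2-iodobut-2-en-1-ol; 10 (R)-2,2-dimethyl-1,3-dioxolane-4-carbaldehyde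
Product: 11 (1S,2Z,4R)-4-[(tert-butyldimethylsilyl)oxy]-1-[(4R)-2,2-dimethyl-1,3-dioxolan-4-yl]-4-[(4S)-2,2-dimethyl-1,3-dioxolan-4-yl]-2-(hydroxymethyl)but-2-en-1-ol
Conditions: CrCl2 (excess), NiCl2 (cat.), DMSO, rt
Reagents that add atoms: none
Why: Nozaki–Hiyama–Kishi coupling, in which the alkenylchromium species tolerates the free hydroxyl, keeps the alkene geometry and should add to the α-alkoxy aldehyde in the Felkin–Anh sense, setting the (S)-carbinol at C6 anti to the dioxolane oxygen.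

Step 6
Reactants: 11 (1S,2Z,4R)-4-[(tert-butyldimethylsilyl)oxy]-1-[(4R)-2,2-dimethyl-1,3-dioxolan-4-yl]-4-[(4S)-2,2-dimethyl-1,3-dioxolan-4-yl]-2-(hydroxymethyl)but-2-en-1-ol
Product: 12 (1S,2Z,4R)-2-[(benzoyloxy)methyl]-4-[(tert-butyldimethylsilyl)oxy]-1-[(4R)-2,2-dimethyl-1,3-dioxolan-4-yl]-4-[(4S)-2,2-dimethyl-1,3-dioxolan-4-yl]but-2-en-1-yl benzoate
Conditions: BzCl, pyridine, DMAP (cat.), CH2Cl2, 0 °C → rt
Reagents that add atoms: benzoyl chloride, O=C(Cl)c1ccccc1
Why: DMAP-catalysed O-acylation should convert the primary C7 and the secondary C6 hydroxyl into the two benzoates of the target in one operation.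

Step 7
Reactants: 12 (1S,2Z,4R)-2-[(benzoyloxy)methyl]-4-[(tert-butyldimethylsilyl)oxy]-1-[(4R)-2,2-dimethyl-1,3-dioxolan-4-yl]-4-[(4S)-2,2-dimethyl-1,3-dioxolan-4-yl]but-2-en-1-yl benzoate
Product: 13 (2S,3Z,5R)-2-(benzoyloxy)-3-[(benzoyloxy)methyl]-5-[(tert-butyldimethylsilyl)oxy]hex-3-enedial
Conditions: H5IO6, EtOAc, 0 °C → rt; filtered and used crude
Reagents that add atoms: none
Why: Periodic acid acts as acid and oxidant in one pot (acetal hydrolysis, then glycol cleavage), so both terminal isopropylidene acetals should be converted into the C1 and C2 formyl groups without touching C3, C6, the silyl ether or the esters.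

Step 8
Reactants: 13 (2S,3Z,5R)-2-(benzoyloxy)-3-[(benzoyloxy)methyl]-5-[(tert-butyldimethylsilyl)oxy]hex-3-enedial
Product: 14 [(3R,4R,5S,6S)-6-(benzoyloxy)-3-[(tert-butyldimethylsilyl)oxy]-4,5-dihydroxycyclohex-1-en-1-yl]methyl benzoate
Conditions: SmI2 (3 equiv), t-BuOH, THF (0.01 M), −78 → −20 °C; then aq. NaHCO3
Reagents that add atoms: none
Why: Single-electron transfer from SmI2 to a formyl group gives a samarium-bound ketyl that adds to the second, samarium-activated formyl group (or couples with a second ketyl), and a further electron transfer and protonation give the diol. The closest known reaction type is the SmI2-mediated intramolecular pinacol coupling of sugar-derived 1,6-dialdehydes to cyclitol cis-diols. The six-membered carbocycle is closed by 6-exo-trig attack of the C1 ketyl carbon on the C2 carbonyl carbon, the (Z)-C4=C5 bond holding the two ends together. The new C1 and C2 centres should be cis because both oxygens are bridged by trivalent samarium in the coupling array, and each should be trans to its neighbouring oxygen (C6–OBz, C3–OTBS) to avoid steric and dipolar repulsion; as these two substituents lie on the same face, both preferences are matched. The step needs C–C coupling to outrun reductive β-elimination of the C6 benzoate and intermolecular coupling, which the preorganised dialdehyde, high dilution, low temperature and the absence of HMPA should secure.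

Step 9
Reactants: 14 [(3R,4R,5S,6S)-6-(benzoyloxy)-3-[(tert-butyldimethylsilyl)oxy]-4,5-dihydroxycyclohex-1-en-1-yl]methyl benzoate
Product: 16 [(3R,4R,5S,6S)-5-(acetyloxy)-6-(benzoyloxy)-3-[(tert-butyldimethylsilyl)oxy]-4-hydroxycyclohex-1-en-1-yl]methyl benzoate, via cyclic orthoacetate 15 (not isolated)
Conditions: MeC(OMe)3, CSA (cat.), CH2Cl2, rt; then 80% aq. AcOH, 0 °C → rt
Reagents that add atoms: trimethyl orthoacetate, CC(OC)(OC)OC; water, O
Why: Acid-catalysed orthoester exchange engages only the cis-1,2-diol, and kinetic hydrolysis of a cyclic orthoacetate opens to the axial ester and equatorial hydroxyl; with C6–OBz pseudoaxial (relief of allylic 1,2-strain against C7), O1 is axial and O2 equatorial, so the acetate should land on O1.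

Step 10
Reactants: 16 [(3R,4R,5S,6S)-5-(acetyloxy)-6-(benzoyloxy)-3-[(tert-butyldimethylsilyl)oxy]-4-hydroxycyclohex-1-en-1-yl]methyl benzoate
Product: 17 [(3R,4S,5S,6S)-5-(acetyloxy)-6-(benzoyloxy)-3,4-dihydroxycyclohex-1-en-1-yl]methyl benzoate
Conditions: HF·pyridine, THF, 0 °C → rt
Reagents that add atoms: none
Why: Fluoride-mediated cleavage of the remaining silyl ether under mildly acidic, non-basic conditions should free O3 without acyl migration or ester cleavage and give the target.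

Compound list
1 | tert-butyldimethyl(prop-2-yn-1-yloxy)silane | C#CCO[Si](C)(C)C(C)(C)C | starting material
2 | (S)-2,2-dimethyl-1,3-dioxolane-4-carbaldehyde | O=C[C@@H]1COC(C)(C)O1 | starting material
3 | lithium acetylide of 1 | [Li]C#CCO[Si](C)(C)C(C)(C)C | intermediate
4 | alkynylzinc bromide of 1 | Br[Zn]C#CCO[Si](C)(C)C(C)(C)C | intermediate
5 | (1R)-4-[(tert-butyldimethylsilyl)oxy]-1-[(4S)-2,2-dimethyl-1,3-dioxolan-4-yl]but-2-yn-1-ol | CC(C)(C)[Si](C)(C)OCC#C[C@@H](O)[C@@H]1COC(C)(C)O1 | intermediate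
6 | sodium cyclic alkenylaluminate (Al bound to O3 and C5, two 2-methoxyethoxy ligands) | [Na+].COCCO[Al-]1(OCCOC)O[C@@H]([C@@H]2COC(C)(C)O2)C=C1CO[Si](C)(C)C(C)(C)C | intermediate
7 | (1R,2Z)-4-[(tert-butyldimethylsilyl)oxy]-1-[(4S)-2,2-dimethyl-1,3-dioxolan-4-yl]-3-iodobut-2-en-1-ol | CC(C)(C)[Si](C)(C)OC/C(I)=C/[C@@H](O)[C@@H]1COC(C)(C)O1 | intermediate
8 | (4S)-4-[(1R,2Z)-1,4-bis[(tert-butyldimethylsilyl)oxy]-3-iodobut-2-en-1-yl]-2,2-dimethyl-1,3-dioxolane | CC(C)(C)[Si](C)(C)OC/C(I)=C/[C@@H](O[Si](C)(C)C(C)(C)C)[C@@H]1COC(C)(C)O1 | intermediate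
9 | (2Z,4R)-4-[(tert-butyldimethylsilyl)oxy]-4-[(4S)-2,2-dimethyl-1,3-dioxolan-4-yl]-2-iodobut-2-en-1-ol | OC/C(I)=C/[C@@H](O[Si](C)(C)C(C)(C)C)[C@@H]1COC(C)(C)O1 | intermediate
10 | (R)-2,2-dimethyl-1,3-dioxolane-4-carbaldehyde | O=C[C@H]1COC(C)(C)O1 | starting material
11 | (1S,2Z,4R)-4-[(tert-butyldimethylsilyl)oxy]-1-[(4R)-2,2-dimethyl-1,3-dioxolan-4-yl]-4-[(4S)-2,2-dimethyl-1,3-dioxolan-4-yl]-2-(hydroxymethyl)but-2-en-1-ol | OC/C(=C/[C@@H](O[Si](C)(C)C(C)(C)C)[C@@H]1COC(C)(C)O1)[C@H](O)[C@H]2COC(C)(C)O2 | intermediate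
12 | (1S,2Z,4R)-2-[(benzoyloxy)methyl]-4-[(tert-butyldimethylsilyl)oxy]-1-[(4R)-2,2-dimethyl-1,3-dioxolan-4-yl]-4-[(4S)-2,2-dimethyl-1,3-dioxolan-4-yl]but-2-en-1-yl benzoate | O=C(OC/C(=C/[C@@H](O[Si](C)(C)C(C)(C)C)[C@@H]1COC(C)(C)O1)[C@H](OC(=O)c2ccccc2)[C@H]3COC(C)(C)O3)c4ccccc4 | intermediate
13 | (2S,3Z,5R)-2-(benzoyloxy)-3-[(benzoyloxy)methyl]-5-[(tert-butyldimethylsilyl)oxy]hex-3-enedial | O=C[C@@H](OC(=O)c1ccccc1)/C(COC(=O)c2ccccc2)=C\[C@@H](O[Si](C)(C)C(C)(C)C)C=O | intermediate
14 | [(3R,4R,5S,6S)-6-(benzoyloxy)-3-[(tert-butyldimethylsilyl)oxy]-4,5-dihydroxycyclohex-1-en-1-yl]methyl benzoate | O[C@H]1[C@@H](O)[C@H](O[Si](C)(C)C(C)(C)C)C=C(COC(=O)c2ccccc2)[C@@H]1OC(=O)c1ccccc1 | intermediate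
15 | cyclic methyl orthoacetate of 14 across O1 and O2 (orthoester carbon unassigned) | COC1(C)O[C@H]2[C@@H](O1)[C@H](O[Si](C)(C)C(C)(C)C)C=C(COC(=O)c3ccccc3)[C@@H]2OC(=O)c4ccccc4 | intermediate
16 | [(3R,4R,5S,6S)-5-(acetyloxy)-6-(benzoyloxy)-3-[(tert-butyldimethylsilyl)oxy]-4-hydroxycyclohex-1-en-1-yl]methyl benzoate | CC(=O)O[C@H]1[C@@H](O)[C@H](O[Si](C)(C)C(C)(C)C)C=C(COC(=O)c2ccccc2)[C@@H]1OC(=O)c1ccccc1 | intermediate
17 | [(3R,4S,5S,6S)-5-(acetyloxy)-6-(benzoyloxy)-3,4-dihydroxycyclohex-1-en-1-yl]methyl benzoate | CC(=O)O[C@H]1[C@@H](O)[C@H](O)C=C(COC(=O)c2ccccc2)[C@@H]1OC(=O)c1ccccc1 | target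

Total step count: 10. Longest linear sequence: 10 steps (1 → 17).

Steps most likely to fail

Step 8. Reductive loss of the benzoate next to the C1 formyl group (β-elimination after ketyl formation) or erosion of the cis/trans selectivity may compete with ring closure. The fallback sets out from 11 and carries O6 and O7 through the cyclisation as a non-acyl tether. Treatment of 11 with t-Bu2Si(OTf)2 and 2,6-lutidine should give the cyclic di-tert-butylsilylene acetal F1. H5IO6 in EtOAc should then unmask the silylene-protected dialdehyde F2, and SmI2 should close it to the silylene-protected cis-diol F3. The diol is capped with 2,2-dimethoxypropane and PPTS as the acetonide F4. Brief exposure to pyridine-buffered HF·pyridine removes the silylene to give the C6,C7-diol F5, which is benzoylated (BzCl, pyridine, DMAP) to the dibenzoate acetonide F6. Hydrolysis of the acetonide with 80% aq. AcOH comes back to the route at 14.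

Step 9. The conformational bias may be too small, so that the orthoester opens toward O2, or the acetyl group may migrate between O1 and O2 during hydrolysis. The fallback sets out from 14 and differentiates the hydroxyls by protection instead of conformation. HF·pyridine gives the triol F7. Butane-2,3-dione, HC(OMe)3 and CSA in MeOH should protect only the trans-diequatorial O2/O3 pair as the butane-2,3-diacetal F8. Ac2O in pyridine then acetylates the one free hydroxyl (O1) to give the acetylated diacetal F9, and TFA/H2O removes the diacetal, coming back to the route at 17.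

Step 5. Facial selectivity in the addition to the α-alkoxy aldehyde may be poor, and the hindered alkenyl iodide may couple slowly. The fallback sets out from 9 (with 10) and does not rely on facial selectivity: the C6 epimer of the diol, the (1R)-diol F10, is separated from 11 and submitted to Mitsunobu esterification with benzoic acid (PPh3, DIAD, THF). This benzoylates O7 and esterifies O6 with inversion, so that both epimers converge on the route at 12.

Further compounds
F1 | step 8 | di-tert-butylsilylene acetal of 11 across O6 and O7 | CC(C)(C)[Si]1(C(C)(C)C)OC/C(=C/[C@@H](O[Si](C)(C)C(C)(C)C)[C@@H]2COC(C)(C)O2)[C@H](O1)[C@H]3COC(C)(C)O3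
F2 | step 8 | (Z)-dialdehyde with O6 and O7 in the di-tert-butylsilylene ring and O3 as TBS ether | O=C[C@H]1O[Si](C(C)(C)C)(C(C)(C)C)OC/C1=C/[C@@H](O[Si](C)(C)C(C)(C)C)C=O
F3 | step 8 | silylene-protected cyclohexene cis-1,2-diol (O3 TBS) | O[C@H]1[C@@H](O)[C@H](O[Si](C)(C)C(C)(C)C)C=C2CO[Si](C(C)(C)C)(C(C)(C)C)O[C@H]12
F4 | step 8 | 1,2-O-isopropylidene derivative of F3 | CC1(C)O[C@H]2[C@@H](O1)[C@H](O[Si](C)(C)C(C)(C)C)C=C3CO[Si](C(C)(C)C)(C(C)(C)C)O[C@H]23
F5 | step 8 | 1,2-O-isopropylidene-3-O-TBS cyclohexene with free C6 and C7 hydroxyls | CC1(C)O[C@H]2[C@@H](O1)[C@H](O[Si](C)(C)C(C)(C)C)C=C(CO)[C@@H]2O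
F6 | step 8 | 6,7-di-O-benzoyl-1,2-O-isopropylidene-3-O-TBS cyclohexene | CC1(C)O[C@H]2[C@@H](O1)[C@H](O[Si](C)(C)C(C)(C)C)C=C(COC(=O)c3ccccc3)[C@@H]2OC(=O)c4ccccc4
F7 | step 9 | [(3R,4S,5S,6S)-6-(benzoyloxy)-3,4,5-trihydroxycyclohex-1-en-1-yl]methyl benzoate | O[C@H]1[C@@H](O)[C@H](O)C=C(COC(=O)c2ccccc2)[C@@H]1OC(=O)c1ccccc1
F8 | step 9 | butane-2,3-diacetal of F7 across O2 and O3 (both acetal carbons S, methoxy groups axial) | O[C@H]1[C@H]2O[C@](C)(OC)[C@@](C)(OC)O[C@@H]2C=C(COC(=O)c3ccccc3)[C@@H]1OC(=O)c4ccccc4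
F9 | step 9 | 1-O-acetyl derivative of F8 | CC(=O)O[C@H]1[C@H]2O[C@](C)(OC)[C@@](C)(OC)O[C@@H]2C=C(COC(=O)c3ccccc3)[C@@H]1OC(=O)c4ccccc4
F10 | step 5 | (1R,2Z,4R)-4-[(tert-butyldimethylsilyl)oxy]-1-[(4R)-2,2-dimethyl-1,3-dioxolan-4-yl]-4-[(4S)-2,2-dimethyl-1,3-dioxolan-4-yl]-2-(hydroxymethyl)but-2-en-1-ol | OC/C(=C/[C@@H](O[Si](C)(C)C(C)(C)C)[C@@H]1COC(C)(C)O1)[C@@H](O)[C@H]2COC(C)(C)O2
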